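The route cuts the C3=C4 double bond of the ten-membered carbocycle (ring A, C1–C10). The feature exploited is the 1,5-relationship of carboxyl C17 (on C8) and ketone carbon C12 (on the C9 side chain). With C12 reduced, they are tied as δ-lactone ring B, whose chair holds the C7 and C10 arms trans-diequatorial and gauche. An intramolecular Horner–Wadsworth–Emmons reaction then joins phosphonoacetate carbon C4 to Z-enal carbon C3. This closes ring A and fixes C2 trans to ester C18 in one operation. Precursor 20 is this lactone bearing a Z-4-oxobut-2-enyl arm on C9 and a 3-methylidene-4-phosphono ester arm on C8.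

Key step: step 14

**Remarks on the chemistry**
- Numbering: ring A = C1–C10 (C1=C2, C3=C4); C11–C12 = side chain on C9; C17 = carboxyl carbon on C8; C18 = carboxyl carbon on C4; C19 = methylidene carbon on C5; C20 = methyl on C9; ring B = C8–C17–O–C12–C11–C9.
- Check of the structures: in 20 and 22 the C7 arm, the C10 arm and the furyl group are equatorial and C20 is axial. The descriptors are 8R,9S,12S, which map onto 8R,9S of the target. C3=C4 is E by CIP although both of its ring bonds are cis. No structure needed a change.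
- C8: a carbon electrophile enters the C8 enolate anti to the axial C20, which would give the C8 epimer of 20. C8 is therefore set by protonation (step 9).
- C8 arm: it is built from a 2-bromoalkene, so the position of C5=C19 is never left to a deprotonation that could also occur at C6.
- Key step base: one equivalent of an amide base is used in place of an amine/ammonium pair, which could shuttle protons and move C5=C19 or isomerise the enal.
- End game: the δ-hydroxy acid would reclose ring B on acidification. It is therefore alkylated as its salt, oxidised, and released under neutral conditions.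
- Assumption: in step 2 the R ligand is taken to give the S carbinol. If Mosher ester analysis of 5 shows the opposite sense, the S ligand is used and nothing else changes.

**Step 1**
Reactants: 1 2,2,6-trimethyl-4H-1,3-dioxin-4-one
Product: 2 [(2,2-dimethyl-6-methylidene-6H-1,3-dioxin-4-yl)oxy]trimethylsilane
Conditions: LDA, THF, −78 °C; TMSCl, −78 → 0 °C
Reagents that add atoms: chlorotrimethylsilane, C[Si](C)(C)Cl
Why: Silyl dienol ether formation, in which LDA removes the γ-proton of the vinylogous ester and TMSCl traps the dienolate on oxygen, giving a γ-nucleophile equivalent to an acetoacetate dianion.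

**Step 2**
Reactants: 2 silyl dienol ether; 3 furan-3-carbaldehyde
Product: 5 6-[(2S)-2-(furan-3-yl)-2-hydroxyethyl]-2,2-dimethyl-4H-1,3-dioxin-4-one, via trimethylsilyl ether 4 (not isolated)
Conditions: Cu(OTf)2 (2 mol%), (R)-Tol-BINAP (2.2 mol%), Bu4N[Ph3SiF2] (4 mol%), THF, −78 °C; then 1 M HCl, THF, 0 °C
Reagents that add atoms: none
Why: Catalytic enantioselective vinylogous Mukaiyama aldol addition, in which a chiral bisphosphine copper dienolate adds through its γ-carbon to the non-enolisable heteroaromatic aldehyde and the ligand selects the aldehyde face, setting C12 as S.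

**Step 3**
Reactants: 5 dioxinone carbinol
Product: 6 (6S)-6-(furan-3-yl)oxane-2,4-dione (enol form: 4-hydroxy-5,6-dihydro-2H-pyran-2-one)
Conditions: K2CO3, MeOH, 23 °C; then 1 M HCl to pH 3
Reagents that add atoms: none
Why: Dioxinone opening and lactonisation (acyl transfer), in which the β-keto acyl unit is unmasked with loss of acetone and the C12 oxygen closes ring B, leaving the C12–O bond and its S configuration untouched.

**Step 4**
Reactants: 6 β-keto lactone
Product: 7 (6S)-6-(furan-3-yl)-2-oxo-5,6-dihydro-2H-pyran-4-yl trifluoromethanesulfonate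
Conditions: Tf2O, iPr2NEt, CH2Cl2, −78 °C
Reagents that add atoms: trifluoromethanesulfonic anhydride, O=S(=O)(OS(=O)(=O)C(F)(F)F)C(F)(F)F
Why: Enol triflate formation, in which the enolised β-keto lactone is sulfonylated on the oxygen at C9, turning C9 into a cross-coupling site.

**Step 5**
Reactants: 7 enol triflate
Product: 8 (6S)-6-(furan-3-yl)-4-(prop-2-en-1-yl)-5,6-dihydro-2H-pyran-2-one
Conditions: allyltributylstannane, Pd2(dba)3 (2.5 mol%), AsPh3 (10 mol%), LiCl, NMP, 23 °C
Reagents that add atoms: allyltributylstannane, C=CC[Sn](CCCC)(CCCC)CCCC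
Why: Stille coupling, in which zerovalent palladium inserts into the electron-poor enol triflate and tin transfers the allyl group at room temperature without base, so the skipped diene should not move into conjugation.

**Step 6**
Reactants: 8 4-allyl dihydropyranone
Product: 10 (4S,6S)-6-(furan-3-yl)-4-methyl-4-(prop-2-en-1-yl)oxan-2-one, via silyl ketene acetal 9 (not isolated)
Conditions: MeLi, CuI, Et2O, 0 °C; TMSCl, 8, −78 → −30 °C; then 0.5 M HCl, THF, 0 °C
Reagents that add atoms: lithium dimethylcuprate, [Li+].C[Cu-]C; chlorotrimethylsilane (into intermediate 9 only), C[Si](C)(C)Cl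
Why: Gilman conjugate addition accelerated by TMSCl, in which the cuprate attacks C9 axially on the half-chair that keeps the C12 furyl group equatorial, so C20 enters trans to furyl and C9 is set as S with the C10 arm equatorial.

**Step 7**
Reactants: 11 3-bromobut-3-en-1-ol
Product: 12 2-bromo-4-iodobut-1-ene
Conditions: I2, PPh3, imidazole, CH2Cl2, 0 °C
Reagents that add atoms: iodine, [I][I]
Why: Appel-type iodination replaces the primary hydroxyl by SN2 and leaves the bromoalkene alone.

**Step 8**
Reactants: 10 lactone; 12 2-bromo-4-iodobut-1-ene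
Product: 13 (3S,4S,6S)-3-(3-bromobut-3-en-1-yl)-6-(furan-3-yl)-4-methyl-4-(prop-2-en-1-yl)oxan-2-one
Conditions: LDA, THF, −78 °C; DMPU, 12, −78 → −30 °C
Reagents that add atoms: none
Why: Lactone enolate alkylation (SN2), in which the primary iodide is attacked by C8 on the face opposite to the axial C20, so the C7 arm first arrives axial and cis to the C10 arm (3S), an outcome that the next step inverts.

**Step 9**
Reactants: 13 (3S)-alkylated lactone
Product: 15 (3R,4S,6S)-3-(3-bromobut-3-en-1-yl)-6-(furan-3-yl)-4-methyl-4-(prop-2-en-1-yl)oxan-2-one, via lithium enolate 14 (not isolated)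
Conditions: LDA, THF, −78 °C; AcOH in THF, −78 °C
Reagents that add atoms: none
Why: Deprotonation and kinetic protonation, in which the planar enolate takes up the proton axially on the face away from the axial C20 (the same bias as in step 8), so the C7 arm becomes equatorial and trans to the C10 arm and C8 is set as R.

**Step 10**
Reactants: 15 (3R)-bromoalkene lactone
Product: 16 methyl 5-[(3R,4S,6S)-6-(furan-3-yl)-4-methyl-2-oxo-4-(prop-2-en-1-yl)oxan-3-yl]-3-methylidenepentanoate
Conditions: BrZnCH2CO2Me (from methyl bromoacetate, Zn, THF), Pd(dba)2 (5 mol%), P(tBu)3 (5 mol%), THF, 23 °C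
Reagents that add atoms: bromo(2-methoxy-2-oxoethyl)zinc (Reformatsky reagent from methyl bromoacetate and zinc), COC(=O)C[Zn]Br
Why: Negishi-type coupling of a Reformatsky reagent, in which the weakly basic zinc enolate hands C4 and C18 to the alkenylpalladium species, so C5=C19 sits where bromine was and the lactone and C8 are not disturbed.

**Step 11**
Reactants: 16 β,γ-unsaturated ester
Product: 18 methyl 2-(diethoxyphosphoryl)-5-[(3R,4S,6S)-6-(furan-3-yl)-4-methyl-2-oxo-4-(prop-2-en-1-yl)oxan-3-yl]-3-methylidenepentanoate (both C4 epimers), via phosphonite 17 (not isolated)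
Conditions: LiHMDS (1.05 equiv), THF, −78 °C; ClP(OEt)2, −78 → 0 °C; then 30% H2O2, 0 °C
Reagents that add atoms: diethyl chlorophosphite, CCOP(Cl)OCC; hydrogen peroxide, OO
Why: C-phosphinylation of an ester enolate followed by oxidation, in which LiHMDS removes only a doubly activated, unhindered C4 proton (not the hindered tertiary C8–H), the soft trivalent phosphorus chloride is attacked by the α-carbon of the dienolate, and H2O2 raises the phosphonite to the phosphonate, the C4 epimer mixture being irrelevant because C4 becomes sp2.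

**Step 12**
Reactants: 18 allyl phosphonate
Product: 19 methyl 2-(diethoxyphosphoryl)-5-{(3R,4S,6S)-6-(furan-3-yl)-4-[(2Z)-4-hydroxybut-2-en-1-yl]-4-methyl-2-oxooxan-3-yl}-3-methylidenepentanoate
Conditions: (Z)-but-2-ene-1,4-diol (3 equiv), Ru(=CH-C6H4-2-OiPr)(SIMes)(S2C6H2Cl2-3,6) (5 mol%), THF, 23 °C
Reagents that add atoms: (Z)-but-2-ene-1,4-diol, OC/C=C\CO
Why: Z-selective (stereoretentive) cross-metathesis, in which the dithiolate ruthenium carbene passes the Z-configured CH–CH2OH unit of the diol to the only monosubstituted alkene, while the 1,1-disubstituted C5=C19 bond and the furan do not take part.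

**Step 13**
Reactants: 19 Z-allylic alcohol
Product: 20 methyl 2-(diethoxyphosphoryl)-5-{(3R,4S,6S)-6-(furan-3-yl)-4-methyl-2-oxo-4-[(2Z)-4-oxobut-2-en-1-yl]oxan-3-yl}-3-methylidenepentanoate
Conditions: Dess–Martin periodinane, NaHCO3, CH2Cl2, 0 °C; used at once
Reagents that add atoms: none
Why: Dess–Martin oxidation under bicarbonate buffering turns the Z-allylic alcohol into the Z-enal without the acid or amine that could isomerise it or deprotonate C4.

**Step 14**
Reactants: 20 Z-enal phosphonoacetate lactone
Product: 22 methyl (3S,4aS,6Z,8E,12aR)-3-(furan-3-yl)-4a-methyl-10-methylidene-1-oxo-3,4,4a,5,10,11,12,12a-octahydro-1H-cyclodeca[c]pyran-9-carboxylate, via sodium phosphonate carbanion 21 (not isolated)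
Conditions: NaHMDS (1.0 equiv), THF (1 mM in 20), −78 °C, then warm to 23 °C
Reagents that add atoms: none
Why: NaHMDS removes the C4 proton, the most acidic one, irreversibly, so only the C19=C5–C4 allyl-type carbanion 21 is present and no proton carrier is left to move C5=C19 or to touch the enal. Carbanion 21 adds through C4 to aldehyde carbon C3 (10-exo-trig, end-to-end closure of carbocyclic ring A onto ring B) and the oxaphosphetane collapses by syn elimination of sodium diethyl phosphate, whereas attack through C19 is only a reversible aldol addition that drains back. The closest known reaction type is the macrocyclic intramolecular Horner–Wadsworth–Emmons olefination, common for large rings and applied here at ring size ten. No stereocentre is created, since C8, C9 and C12 are spectators and C4 loses its undefined configuration. The step needs C2 trans to C18 and an intact Z C1=C2 bond: the first follows from the usual preference of α-substituted phosphonoacetates for the aldehyde residue anti to the ester and from the lower strain of the ring-cis geometry, the second from the absence of nucleophilic amine and of excess base. Closure over oligomerisation is secured by the chair of ring B, which holds the C7 and C10 arms trans-diequatorial and gauche with the furyl group equatorial, together with high dilution.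

**Step 15**
Reactants: 22 bicyclic lactone ester
Product: 24 diallyl (1E,3Z,6S,7R)-6-[(2S)-2-(furan-3-yl)-2-hydroxyethyl]-6-methyl-10-methylidenecyclodeca-1,3-diene-1,7-dicarboxylate, via dilithium dicarboxylate 23 (not isolated)
Conditions: LiOH, THF/H2O 3:1, 23 → 45 °C; solid CO2, evaporate, toluene azeotrope; allyl bromide, DMF, 23 °C
Reagents that add atoms: lithium hydroxide, [Li+].[OH-]; allyl bromide, C=CCBr
Why: Saponification opens ring B and cleaves the C18 methyl ester, and the dicarboxylate is O-alkylated as such by SN2 on allyl bromide, so the hydroxy acid never meets acid and cannot reclose, while C8 is safe because a carboxylate α-carbon is not deprotonated.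

**Step 16**
Reactants: 24 hydroxy diallyl ester
Product: 25 diallyl (1E,3Z,6S,7R)-6-[2-(furan-3-yl)-2-oxoethyl]-6-methyl-10-methylidenecyclodeca-1,3-diene-1,7-dicarboxylate
Conditions: Dess–Martin periodinane, NaHCO3, CH2Cl2, 0 → 23 °C
Reagents that add atoms: none
Why: Dess–Martin oxidation of the secondary furyl carbinol erases the auxiliary stereocentre C12, gives the 3-acylfuran and removes the hydroxyl that could re-form ring B.

**Step 17**
Reactants: 25 keto diallyl ester
Product: 26 (1E,3Z,6S,7R)-6-[2-(furan-3-yl)-2-oxoethyl]-6-methyl-10-methylidenecyclodeca-1,3-diene-1,7-dicarboxylic acid (target)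
Conditions: Pd(PPh3)4 (5 mol%), morpholine, THF, 23 °C; then 10% citric acid
Reagents that add atoms: none
Why: Tsuji–Trost deallylation, in which zerovalent palladium ionises both allyl esters and morpholine captures the allyl units under neutral conditions, so the hindered C17 ester falls without hydroxide and C8, the ketone, the Z,E-diene and C5=C19 stay as they are.

**Compound list**
1 | 2,2,6-trimethyl-4H-1,3-dioxin-4-one | CC1=CC(=O)OC(C)(C)O1 | starting material
2 | [(2,2-dimethyl-6-methylidene-6H-1,3-dioxin-4-yl)oxy]trimethylsilane | C=C1C=C(O[Si](C)(C)C)OC(C)(C)O1 | intermediate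
3 | furan-3-carbaldehyde | O=Cc1ccoc1 | starting material
4 | trimethylsilyl ether of 5 (S) | C[Si](C)(C)O[C@H](c1ccoc1)CC1=CC(=O)OC(C)(C)O1 | intermediate
5 | 6-[(2S)-2-(furan-3-yl)-2-hydroxyethyl]-2,2-dimethyl-4H-1,3-dioxin-4-one | O[C@H](c1ccoc1)CC1=CC(=O)OC(C)(C)O1 | intermediate
6 | (6S)-6-(furan-3-yl)oxane-2,4-dione | O=C1CC(=O)O[C@H](c2ccoc2)C1 | intermediate
7 | (6S)-6-(furan-3-yl)-2-oxo-5,6-dihydro-2H-pyran-4-yl trifluoromethanesulfonate | O=C1C=C(OS(=O)(=O)C(F)(F)F)C[C@@H](c2ccoc2)O1 | intermediate
8 | (6S)-6-(furan-3-yl)-4-(prop-2-en-1-yl)-5,6-dihydro-2H-pyran-2-one | C=CCC1=CC(=O)O[C@H](c2ccoc2)C1 | intermediate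
9 | trimethylsilyl ketene acetal of 10 (4S,6S) | C=CC[C@]1(C)C=C(O[Si](C)(C)C)O[C@H](c2ccoc2)C1 | intermediate
10 | (4S,6S)-6-(furan-3-yl)-4-methyl-4-(prop-2-en-1-yl)oxan-2-one | C=CC[C@]1(C)CC(=O)O[C@H](c2ccoc2)C1 | intermediate
11 | 3-bromobut-3-en-1-ol | C=C(Br)CCO | starting material
12 | 2-bromo-4-iodobut-1-ene | C=C(Br)CCI | intermediate
13 | (3S,4S,6S)-3-(3-bromobut-3-en-1-yl)-6-(furan-3-yl)-4-methyl-4-(prop-2-en-1-yl)oxan-2-one | C=C(Br)CC[C@@H]1C(=O)O[C@H](c2ccoc2)C[C@]1(C)CC=C | intermediate
14 | lithium enolate of 13 and 15 | C=C(Br)CCC1=C([O-])O[C@H](c2ccoc2)C[C@]1(C)CC=C.[Li+] | intermediate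
15 | (3R,4S,6S)-3-(3-bromobut-3-en-1-yl)-6-(furan-3-yl)-4-methyl-4-(prop-2-en-1-yl)oxan-2-one | C=C(Br)CC[C@H]1C(=O)O[C@H](c2ccoc2)C[C@]1(C)CC=C | intermediate
16 | methyl 5-[(3R,4S,6S)-6-(furan-3-yl)-4-methyl-2-oxo-4-(prop-2-en-1-yl)oxan-3-yl]-3-methylidenepentanoate | C=C(CC(=O)OC)CC[C@H]1C(=O)O[C@H](c2ccoc2)C[C@]1(C)CC=C | intermediate
17 | diethyl phosphonite at C4 of 16 | C=C(C(P(OCC)OCC)C(=O)OC)CC[C@H]1C(=O)O[C@H](c2ccoc2)C[C@]1(C)CC=C | intermediate
18 | methyl 2-(diethoxyphosphoryl)-5-[(3R,4S,6S)-6-(furan-3-yl)-4-methyl-2-oxo-4-(prop-2-en-1-yl)oxan-3-yl]-3-methylidenepentanoate | C=C(C(P(=O)(OCC)OCC)C(=O)OC)CC[C@H]1C(=O)O[C@H](c2ccoc2)C[C@]1(C)CC=C | intermediate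
19 | Z-allylic alcohol: 18 with a (2Z)-4-hydroxybut-2-en-1-yl arm on C9 | C=C(C(P(=O)(OCC)OCC)C(=O)OC)CC[C@H]1C(=O)O[C@H](c2ccoc2)C[C@]1(C)C/C=C\CO | intermediate
20 | key-step precursor: 18 with a (2Z)-4-oxobut-2-en-1-yl arm on C9 (8R,9S,12S) | C=C(C(P(=O)(OCC)OCC)C(=O)OC)CC[C@H]1C(=O)O[C@H](c2ccoc2)C[C@]1(C)C/C=C\C=O | intermediate
21 | sodium salt of the C4 carbanion of 20 | [Na+].C=C([C-](P(=O)(OCC)OCC)C(=O)OC)CC[C@H]1C(=O)O[C@H](c2ccoc2)C[C@]1(C)C/C=C\C=O | intermediate
22 | methyl (3S,4aS,6Z,8E,12aR)-3-(furan-3-yl)-4a-methyl-10-methylidene-1-oxo-3,4,4a,5,10,11,12,12a-octahydro-1H-cyclodeca[c]pyran-9-carboxylate (ring A trans-fused to ring B; 8R,9S,12S) | C=C1CC[C@H]2C(=O)O[C@H](c3ccoc3)C[C@]2(C)C/C=C\C=C/1C(=O)OC | intermediate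
23 | dilithium (1E,3Z,6S,7R)-6-[(2S)-2-(furan-3-yl)-2-hydroxyethyl]-6-methyl-10-methylidenecyclodeca-1,3-diene-1,7-dicarboxylate | [Li+].[Li+].C=C1CC[C@@H](C(=O)[O-])[C@](C)(C[C@H](O)c2ccoc2)C/C=C\C=C/1C(=O)[O-] | intermediate
24 | diallyl (1E,3Z,6S,7R)-6-[(2S)-2-(furan-3-yl)-2-hydroxyethyl]-6-methyl-10-methylidenecyclodeca-1,3-diene-1,7-dicarboxylate | C=C1CC[C@@H](C(=O)OCC=C)[C@](C)(C[C@H](O)c2ccoc2)C/C=C\C=C/1C(=O)OCC=C | intermediate
25 | diallyl (1E,3Z,6S,7R)-6-[2-(furan-3-yl)-2-oxoethyl]-6-methyl-10-methylidenecyclodeca-1,3-diene-1,7-dicarboxylate | C=C1CC[C@@H](C(=O)OCC=C)[C@](C)(CC(=O)c2ccoc2)C/C=C\C=C/1C(=O)OCC=C | intermediate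
26 | (1E,3Z,6S,7R)-6-[2-(furan-3-yl)-2-oxoethyl]-6-methyl-10-methylidenecyclodeca-1,3-diene-1,7-dicarboxylic acid | C=C1CC[C@@H](C(=O)O)[C@](C)(CC(=O)c2ccoc2)C/C=C\C=C/1C(=O)O | target

Total step count: 17. Longest linear sequence: 16 steps (steps 1–6 and 8–17, from 1).

**Steps most likely to fail**

1. **Step 14.** Ring closure may lose to intermolecular olefination. The Z-enal may drift to the E isomer, which cannot reach C4. The carbanion may also stall at the reversible adduct stage because of transannular strain.
 - Fallback: move the ring-closing event to C1=C2.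
 - Phosphonate 18 is olefinated intermolecularly with acrolein (LiCl, DBU, MeCN) to methyl (2E)-2-{4-[(3R,4S,6S)-6-(furan-3-yl)-4-methyl-2-oxo-4-(prop-2-en-1-yl)oxan-3-yl]but-1-en-2-yl}penta-2,4-dienoate F1.
 - Ring-closing metathesis (second-generation Grubbs catalyst, RuCl2(=CHPh)(SIMes)(PCy3), dilute toluene) between the allyl arm and the terminal vinyl group then closes ring A, with ring strain favouring Z at C1=C2.
 - The fallback sets out from 18 and comes back at 22.

2. **Step 9.** Enolisation of the hindered tertiary C8–H may be incomplete, the bromoalkene may lose HBr to the amide base, or facial selectivity of protonation may be poor.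
 - Fallback: make the C6–C7 bond by conjugate addition, so that C8 is protonated under mild conditions.
 - Lactone 10 is aminomethylated (LDA; Eschenmoser's salt) to the Mannich base F2.
 - Quaternisation and elimination (MeI; NaHCO3) give the α-methylidene lactone F3.
 - Allyl acetoacetate adds to C7 (catalytic DBU, THF). The transient C8 enolate is protonated by the β-keto ester on the face away from C20, giving the Michael adduct F4.
 - Pd(PPh3)4 and morpholine remove the allyl ester with decarboxylation to the methyl ketone F5.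
 - KHMDS and N-(5-chloropyridin-2-yl)bis(trifluoromethanesulfonimide) at −78 °C give the terminal enol triflate F6, which replaces bromide 15 in the coupling of step 10.
 - The fallback sets out from 10 and comes back at 16.

3. **Step 11.** The dienolate may react on oxygen or through C19, may close onto C17 in a Dieckmann manner, or C5=C19 may slip into conjugation during oxidation and work-up.
 - Fallback: form the C4–C5 bond with phosphorus already in place.
 - Bromoalkene 15 is coupled with the sodium enolate of methyl diethylphosphonoacetate under Pd(dba)2/P(tBu)3 catalysis (enolate alkenylation of the malonate type).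
 - The product stays as its stabilised anion until a cold acetic acid quench protonates C4.
 - The fallback sets out from 15, skips 16 and comes back at 18. No compound outside the list is made (F0).

**Further compounds**
F1 | step 14 | methyl (2E)-2-{4-[(3R,4S,6S)-6-(furan-3-yl)-4-methyl-2-oxo-4-(prop-2-en-1-yl)oxan-3-yl]but-1-en-2-yl}penta-2,4-dienoate | C=C/C=C(/C(=O)OC)C(=C)CC[C@H]1C(=O)O[C@H](c2ccoc2)C[C@]1(C)CC=C
F2 | step 9 | (4S,6S)-3-[(dimethylamino)methyl]-6-(furan-3-yl)-4-methyl-4-(prop-2-en-1-yl)oxan-2-one | CN(C)CC1C(=O)O[C@H](c2ccoc2)C[C@]1(C)CC=C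
F3 | step 9 | (4S,6S)-6-(furan-3-yl)-4-methyl-3-methylidene-4-(prop-2-en-1-yl)oxan-2-one | C=C1C(=O)O[C@H](c2ccoc2)C[C@]1(C)CC=C
F4 | step 9 | allyl 2-{[(3R,4S,6S)-6-(furan-3-yl)-4-methyl-2-oxo-4-(prop-2-en-1-yl)oxan-3-yl]methyl}-3-oxobutanoate | CC(=O)C(C(=O)OCC=C)C[C@H]1C(=O)O[C@H](c2ccoc2)C[C@]1(C)CC=C
F5 | step 9 | (3R,4S,6S)-6-(furan-3-yl)-4-methyl-3-(3-oxobutyl)-4-(prop-2-en-1-yl)oxan-2-one | CC(=O)CC[C@H]1C(=O)O[C@H](c2ccoc2)C[C@]1(C)CC=C
F6 | step 9 | 4-[(3R,4S,6S)-6-(furan-3-yl)-4-methyl-2-oxo-4-(prop-2-en-1-yl)oxan-3-yl]but-1-en-2-yl trifluoromethanesulfonate | C=C(OS(=O)(=O)C(F)(F)F)CC[C@H]1C(=O)O[C@H](c2ccoc2)C[C@]1(C)CC=C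
F0 | step 11 | none | none
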